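C1, the quaternary oxygen-bearing carbon shared by rings B, C and D, is bonded to C9a, the enamine carbon shared by rings A and B, which stands at the ketone oxidation level; C1–C9a is therefore a latent α-hydroxy ketone inside six-membered ring C, and the C1 oxygen with the C13–C14 propionate arm on C12 makes up γ-lactone D.
Retrosynthetic cuts, in order: N4–C5 and N4=C9a (rings A and B); C1–C9a and O–C14 (rings C and D, one operation); C1–C2 (ketone from a thioester and an alkylzinc); C11–C12 (aldol); C9–C10 (nitro-Michael).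
Forward order: the chain is joined C9–C10, then C11–C12, then C1–C2; rings C and D close together, then ring B (imine), then ring A (N-alkylation to the enamine); lactone E arrives complete with the C2–C3 fragment.
Stereochemistry: C10 from an amine-catalysed Michael addition; C13 from an oxazolidinone alkylation; C11 and C12 from a Felkin-controlled anti boron aldol; C3 from D-serine, C18 from Felkin addition to the serine aldehyde, C20 from hydrogenation; C1 from a reversible ketol closure gated by lactonization.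
Key step: step 19

Remark on numbering: N4; C1, C2, C3 and C9a with N4 form ring B; C5–C9 and C9a with N4 form ring A; C9a, C9, C10 (ethyl), C11 (OH), C12 and C1 form ring C; C13 (methyl) and C14 (C=O) complete lactone D; C18–C21 are lactone E on C3.
Remark on spectator groups: the C3 nitrogen is carried as a tert-butyl carbamate, which tolerates zinc insertion and does not leave from the β-amino ketone under weakly basic carbene conditions; C9 is stereogenic only in intermediates and its configuration is immaterial.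

Step 1
Reactants: 1 6-chlorohexan-1-ol
Product: 2 6-chlorohexanal
Conditions: TEMPO (cat.), KBr (cat.), NaOCl, NaHCO3, CH2Cl2/H2O, 0 °C
Reagents that add atoms: none
Why: The nitroxyl-catalysed hypochlorite oxidation (Anelli oxidation) should stop at the aldehyde and leave the primary chloride untouched.

Step 2
Reactants: 3 propanal; 4 nitromethane
Product: 5 1-nitrobutan-2-ol (racemic)
Conditions: 4 (5 equiv), NaOH (cat.), MeOH/H2O, 0 °C → rt
Reagents that add atoms: none
Why: The Henry (nitroaldol) reaction of an unhindered aldehyde with excess nitromethane under catalytic hydroxide should give the β-nitro alcohol, whose stereocentre is removed in the next step.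

Step 3
Reactants: 5 1-nitrobutan-2-ol
Product: 7 (E)-1-nitrobut-1-ene, via mesylate 6 (not isolated)
Conditions: MsCl, Et3N, CH2Cl2, 0 °C
Reagents that add atoms: none
Why: Mesylation followed by E1cB elimination of the acidic β-nitro mesylate should give the conjugated E nitroalkene.

Step 4
Reactants: 2 6-chlorohexanal; 7 (E)-1-nitrobut-1-ene
Product: 8 (2S)-6-chloro-2-[(2S)-1-nitrobutan-2-yl]hexanal
Conditions: (R)-2-[diphenyl(trimethylsilyloxy)methyl]pyrrolidine (10 mol%), PhCO2H (10 mol%), toluene, 0 °C → rt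
Reagents that add atoms: none
Why: In this enamine-catalysed asymmetric Michael addition to a nitroalkene the (R)-diarylprolinol silyl ether shields one face of the E enamine of 2 and the acyclic synclinal transition state should deliver the syn adduct, fixing C10 as S (the C9 centre formed alongside is lost later).

Step 5
Reactants: 8 (2S)-6-chloro-2-[(2S)-1-nitrobutan-2-yl]hexanal
Product: 9 (5S,6S)-1-chloro-5-(dimethoxymethyl)-6-(nitromethyl)octane
Conditions: HC(OMe)3, p-TsOH·H2O (cat.), MeOH, rt
Reagents that add atoms: trimethyl orthoformate COC(OC)OC; methanol CO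
Why: Acid-catalysed acetalization masks the C9a aldehyde so that the two chain ends stay distinguishable when the nitro group is turned into the C11 aldehyde.

Step 6
Reactants: 9 (5S,6S)-1-chloro-5-(dimethoxymethyl)-6-(nitromethyl)octane
Product: 11 (2S,3S)-7-chloro-3-(dimethoxymethyl)-2-ethylheptanal, via sodium nitronate 10 (not isolated)
Conditions: NaOMe, MeOH, 0 °C; then O3, CH2Cl2/MeOH, −78 °C; N2 purge, pH 7 buffer
Reagents that add atoms: ozone [O-][O+]=O
Why: In this ozonolytic Nef reaction the C=N bond of the nitronate is cleaved at low temperature in a medium that does not enolize the new aldehyde, so C10 should keep its configuration.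

Step 7
Reactants: 12 (4S)-4-benzyl-3-propanoyl-1,3-oxazolidin-2-one; 13 tert-butyl bromoacetate
Product: 15 tert-butyl (3R)-4-[(4S)-4-benzyl-2-oxo-1,3-oxazolidin-3-yl]-3-methyl-4-oxobutanoate, via sodium enolate 14 (not isolated)
Conditions: NaN(SiMe3)2, THF, −78 °C; then 13, −78 → −40 °C
Reagents that add atoms: none
Why: In this Evans alkylation the chelated Z sodium enolate is attacked on the face opposite the benzyl group, which should set C13 as R.

Step 8
Reactants: 15 tert-butyl (3R)-4-[(4S)-4-benzyl-2-oxo-1,3-oxazolidin-3-yl]-3-methyl-4-oxobutanoate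
Product: 16 4-tert-butyl 1-methyl (2R)-2-methylbutanedioate
Conditions: NaOMe (cat.), MeOH, 0 °C
Reagents that add atoms: methanol CO
Why: Methoxide-catalysed transesterification attacks the exocyclic imide carbonyl, which is far more electrophilic than the tert-butyl ester, and the short cold exposure should not epimerize C13.

Step 9
Reactants: 16 4-tert-butyl 1-methyl (2R)-2-methylbutanedioate
Product: 17 (3R)-4-methoxy-3-methyl-4-oxobutanoic acid
Conditions: CF3CO2H, CH2Cl2, rt
Reagents that add atoms: none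
Why: Acidolysis removes the tert-butyl ester as isobutene and leaves the methyl ester, so the C1 carboxyl is freed selectively.

Step 10
Reactants: 17 (3R)-4-methoxy-3-methyl-4-oxobutanoic acid
Product: 18 methyl (2R)-2-methyl-4-oxo-4-(phenylsulfanyl)butanoate
Conditions: PhSH, DCC, DMAP (cat.), CH2Cl2, 0 °C → rt
Reagents that add atoms: thiophenol Sc1ccccc1
Why: Carbodiimide-mediated (Steglich-type) thioesterification gives a C1 acyl group that is soft-enolizable for the aldol and reactive toward palladium for the ketone synthesis, with no stereocentre next to the activated carboxyl.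

Step 11
Reactants: 18 methyl (2R)-2-methyl-4-oxo-4-(phenylsulfanyl)butanoate; 11 (2S,3S)-7-chloro-3-(dimethoxymethyl)-2-ethylheptanal
Product: 20 methyl (2R,3R,4R,5S,6S)-10-chloro-6-(dimethoxymethyl)-5-ethyl-4-hydroxy-2-methyl-3-[(phenylsulfanyl)carbonyl]decanoate, via enol borinate 19 (not isolated)
Conditions: (c-C6H11)2BCl, Et3N, Et2O, 0 °C; then 11, −78 → −20 °C; MeOH/pH 7 buffer
Reagents that add atoms: none
Why: In this boron-mediated anti aldol reaction (c-C6H11)2BCl/Et3N enolizes only the thioester to the E(O) enol borinate, whose chair Zimmerman–Traxler transition state gives the 11,12-anti adduct, while Felkin–Anh attack on the aldehyde (anti to the branched C9 substituent) sets C11 and allylic-strain control in the enolate (C13–H eclipsing the double bond, approach past the flat ester and anti to the methyl group) lets the C13 centre reinforce the same C12 configuration.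

Step 12
Reactants: 20 methyl (2R,3R,4R,5S,6S)-10-chloro-6-(dimethoxymethyl)-5-ethyl-4-hydroxy-2-methyl-3-[(phenylsulfanyl)carbonyl]decanoate
Product: 21 methyl (2R,3R,4R,5S,6S)-4-{[tert-butyl(dimethyl)silyl]oxy}-10-chloro-6-(dimethoxymethyl)-5-ethyl-2-methyl-3-[(phenylsulfanyl)carbonyl]decanoate
Conditions: TBSOTf, 2,6-lutidine, CH2Cl2, −78 → 0 °C
Reagents that add atoms: tert-butyldimethylsilyl trifluoromethanesulfonate CC(C)(C)[Si](C)(C)OS(=O)(=O)C(F)(F)F
Why: Silylation of the hindered secondary alcohol with the silyl triflate, done without delay, blocks the C11 oxygen from lactonizing onto C14 here and in the key step.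

Step 13
Reactants: 22 tert-butyl (4R)-4-formyl-2,2-dimethyl-1,3-oxazolidine-3-carboxylate; 23 methyl 2-(bromomethyl)prop-2-enoate
Product: 26 tert-butyl (4R)-2,2-dimethyl-4-[(2S)-4-methylidene-5-oxooxolan-2-yl]-1,3-oxazolidine-3-carboxylate, via allylzinc bromide 24 (not isolated), via hydroxy ester 25 (not isolated)
Conditions: Zn dust (activated), THF, rt → 50 °C; aq NH4Cl
Reagents that add atoms: none
Why: In this Dreiding–Schmidt reaction the allylzinc should add to the D-serine-derived aldehyde through a non-chelated Felkin–Anh transition state to give mainly the anti amino alcohol arrangement (C18 S), the zinc alkoxide then closes the lactone with loss of methoxide, and the minor syn isomer is removed by chromatography.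

Step 14
Reactants: 26 tert-butyl (4R)-2,2-dimethyl-4-[(2S)-4-methylidene-5-oxooxolan-2-yl]-1,3-oxazolidine-3-carboxylate
Product: 27 tert-butyl (4R)-2,2-dimethyl-4-[(2S,4S)-4-methyl-5-oxooxolan-2-yl]-1,3-oxazolidine-3-carboxylate
Conditions: H2 (1 atm), 5% Rh/Al2O3, EtOAc, rt
Reagents that add atoms: none
Why: Heterogeneous hydrogenation should add hydrogen to the exocyclic alkene from the lactone face remote from the bulky oxazolidine on C18, so the new methyl group ends cis to that substituent (C20 S).

Step 15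
Reactants: 27 tert-butyl (4R)-2,2-dimethyl-4-[(2S,4S)-4-methyl-5-oxooxolan-2-yl]-1,3-oxazolidine-3-carboxylate
Product: 28 tert-butyl N-[(1R)-2-hydroxy-1-[(2S,4S)-4-methyl-5-oxooxolan-2-yl]ethyl]carbamate
Conditions: p-TsOH·H2O (cat.), MeOH, rt
Reagents that add atoms: none
Why: Acid-catalysed transacetalization removes the N,O-isopropylidene group under conditions that leave the carbamate and the γ-lactone in place.

Step 16
Reactants: 28 tert-butyl N-[(1R)-2-hydroxy-1-[(2S,4S)-4-methyl-5-oxooxolan-2-yl]ethyl]carbamate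
Product: 29 tert-butyl N-[(1S)-2-iodo-1-[(2S,4S)-4-methyl-5-oxooxolan-2-yl]ethyl]carbamate
Conditions: I2, PPh3, imidazole, CH2Cl2, 0 °C → rt
Reagents that add atoms: iodine II
Why: Appel-type iodination through the alkoxyphosphonium salt replaces the primary hydroxyl by iodide without touching C3 (the descriptor changes only because iodine raises the priority of C2).

Step 17
Reactants: 29 tert-butyl N-[(1S)-2-iodo-1-[(2S,4S)-4-methyl-5-oxooxolan-2-yl]ethyl]carbamate; 21 methyl (2R,3R,4R,5S,6S)-4-{[tert-butyl(dimethyl)silyl]oxy}-10-chloro-6-(dimethoxymethyl)-5-ethyl-2-methyl-3-[(phenylsulfanyl)carbonyl]decanoate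
Product: 31 methyl (2R,3R,4R,5S,6S)-3-{(3R)-3-[(tert-butoxycarbonyl)amino]-3-[(2S,4S)-4-methyl-5-oxooxolan-2-yl]propanoyl}-4-{[tert-butyl(dimethyl)silyl]oxy}-10-chloro-6-(dimethoxymethyl)-5-ethyl-2-methyldecanoate, via alkylzinc iodide 30 (not isolated)
Conditions: Zn dust (I2-activated), DMF, rt; then 21, PdCl2(PPh3)2 (10 mol%), toluene/DMF, rt → 40 °C
Reagents that add atoms: none
Why: Zinc insertion gives a β-amido alkylzinc iodide stabilised by carbamate coordination, and the Fukuyama coupling (insertion of zerovalent palladium into the acyl–sulfur bond, transmetalation, reductive elimination) forms the C1–C2 ketone without base, so C12 and the lactone, ester, acetal and chloride groups should be untouched.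

Step 18
Reactants: 31 methyl (2R,3R,4R,5S,6S)-3-{(3R)-3-[(tert-butoxycarbonyl)amino]-3-[(2S,4S)-4-methyl-5-oxooxolan-2-yl]propanoyl}-4-{[tert-butyl(dimethyl)silyl]oxy}-10-chloro-6-(dimethoxymethyl)-5-ethyl-2-methyldecanoate
Product: 32 methyl (2R,3R,4R,5S,6S)-3-{(3R)-3-[(tert-butoxycarbonyl)amino]-3-[(2S,4S)-4-methyl-5-oxooxolan-2-yl]propanoyl}-4-{[tert-butyl(dimethyl)silyl]oxy}-10-chloro-5-ethyl-6-formyl-2-methyldecanoate
Conditions: PPTS (cat.), acetone/H2O (10:1), 45 °C
Reagents that add atoms: water O
Why: Mild acid hydrolysis of the dimethyl acetal frees the C9a aldehyde while the secondary silyl ether and the carbamate survive.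

Step 19
Reactants: 32 methyl (2R,3R,4R,5S,6S)-3-{(3R)-3-[(tert-butoxycarbonyl)amino]-3-[(2S,4S)-4-methyl-5-oxooxolan-2-yl]propanoyl}-4-{[tert-butyl(dimethyl)silyl]oxy}-10-chloro-5-ethyl-6-formyl-2-methyldecanoate
Product: 34 tert-butyl N-[(1R)-2-[(3R,3aR,4R,5S,6S,7aR)-4-{[tert-butyl(dimethyl)silyl]oxy}-6-(4-chlorobutyl)-5-ethyl-3-methyl-2,7-dioxooctahydro-1-benzofuran-7a-yl]-1-[(2S,4S)-4-methyl-5-oxooxolan-2-yl]ethyl]carbamate, via ketol 33 (not isolated)
Conditions: 2-(pentafluorophenyl)-6,7-dihydro-5H-pyrrolo[2,1-c][1,2,4]triazol-2-ium tetrafluoroborate (20 mol%), Et3N (0.5 equiv), CH2Cl2, rt → 40 °C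
Reagents that add atoms: none
Why: The triazolylidene released by the amine adds to the C9a aldehyde, proton transfer gives the Breslow intermediate, and this acyl anion equivalent attacks the C1 ketone before the carbene is expelled, which is the known carbene-catalysed intramolecular crossed aldehyde–ketone benzoin route to six-membered α-ketols. Ring C closes by a 6-exo-trig addition of C9a to the C1 carbonyl and ring D by a 5-exo-trig acyl substitution of the C1 hydroxyl on the C14 methyl ester with loss of methanol. C1 is the only new stereocentre: the ketol addition is reversible through the same carbene adduct whereas lactonization is not, and only the C1 epimer with its oxygen cis to the C12 side chain (fixed by the C12 and C13 centres of step 11) can reach C14, so the equilibrium should drain into the cis-fused lactone 34. Chemoselectivity rests on the aldehyde being the only carbonyl that can form a Breslow intermediate and on the ketone being the only electrophile at six-ring distance, and the weak amine base is chosen so that C12 is not epimerized and neither the C11 silyloxy group nor the C3 carbamate is eliminated from the β-substituted ketone. The silyl ether keeps the C11 oxygen from competing for C14, and C9 may epimerize freely because it later becomes the enamine carbon.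

Step 20
Reactants: 34 the bicyclic keto lactone of step 19
Product: 36 tricyclic imine (N4=C9a 1-pyrroline; rings B C D closed; C9–H and 4-chlorobutyl chain kept; 11-O-TBS), via primary amine 35 (not isolated)
Conditions: CF3CO2H/CH2Cl2 (1:5), 0 °C; evaporate; NaOAc, 4 Å molecular sieves, CH2Cl2, rt
Reagents that add atoms: none
Why: Acidolysis of the carbamate frees the C3 amine, which under acetate buffering condenses with the C9a ketone (5-exo-trig addition, then dehydration) far faster than it can open lactone E, closing ring B as the cyclic imine.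

Step 21
Reactants: 36 tricyclic imine
Product: 39 11-O-(tert-butyldimethylsilyl) ether of the target, via alkyl iodide 37 (not isolated), via iminium iodide 38 (not isolated)
Conditions: NaI, iPr2NEt, MeCN (high dilution), 70 °C
Reagents that add atoms: none
Why: Finkelstein exchange followed by intramolecular N-alkylation of the imine nitrogen (7-exo-tet) closes ring A as an iminium salt, and deprotonation at C9, the only enolizable position because C1 is quaternary, gives the C9=C9a enamine.

Step 22
Reactants: 39 11-O-(tert-butyldimethylsilyl) ether of the target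
Product: 40 CNP0154902.3
Conditions: HF·pyridine, pyridine, THF, 0 °C → rt; aq NaHCO3
Reagents that add atoms: none
Why: Buffered fluoride cleaves the Si–O bond without base, so the freed C11 hydroxyl should not translactonize onto C14, and the enamine protonated in the medium is regenerated on bicarbonate work-up.

Compound list
1 | 6-chlorohexan-1-ol | OCCCCCCCl | starting material
2 | 6-chlorohexanal | O=CCCCCCCl | intermediate
3 | propanal | CCC=O | starting material
4 | nitromethane | C[N+](=O)[O-] | starting material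
5 | 1-nitrobutan-2-ol (racemic) | CCC(O)C[N+](=O)[O-] | intermediate
6 | 1-nitrobutan-2-yl methanesulfonate (racemic) | CCC(OS(C)(=O)=O)C[N+](=O)[O-] | intermediate (not isolated)
7 | (E)-1-nitrobut-1-ene | CC/C=C/[N+](=O)[O-] | intermediate
8 | (2S)-6-chloro-2-[(2S)-1-nitrobutan-2-yl]hexanal | O=C[C@@H](CCCCCl)[C@H](CC)C[N+](=O)[O-] | intermediate
9 | (5S,6S)-1-chloro-5-(dimethoxymethyl)-6-(nitromethyl)octane | COC(OC)[C@@H](CCCCCl)[C@H](CC)C[N+](=O)[O-] | intermediate
10 | sodium nitronate of 9 | COC(OC)[C@@H](CCCCCl)[C@H](CC)C=[N+]([O-])[O-].[Na+] | intermediate (not isolated)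
11 | (2S,3S)-7-chloro-3-(dimethoxymethyl)-2-ethylheptanal | O=C[C@@H](CC)[C@H](CCCCCl)C(OC)OC | intermediate
12 | (4S)-4-benzyl-3-propanoyl-1,3-oxazolidin-2-one | CCC(=O)N1[C@@H](Cc2ccccc2)COC1=O | starting material
13 | tert-butyl bromoacetate | CC(C)(C)OC(=O)CBr | starting material
14 | sodium (Z)-enolate of 12 | C/C=C(\[O-])N1[C@@H](Cc2ccccc2)COC1=O.[Na+] | intermediate (not isolated)
15 | tert-butyl (3R)-4-[(4S)-4-benzyl-2-oxo-1,3-oxazolidin-3-yl]-3-methyl-4-oxobutanoate | CC(C)(C)OC(=O)C[C@@H](C)C(=O)N1[C@@H](Cc2ccccc2)COC1=O | intermediate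
16 | 4-tert-butyl 1-methyl (2R)-2-methylbutanedioate | COC(=O)[C@H](C)CC(=O)OC(C)(C)C | intermediate
17 | (3R)-4-methoxy-3-methyl-4-oxobutanoic acid | COC(=O)[C@H](C)CC(=O)O | intermediate
18 | methyl (2R)-2-methyl-4-oxo-4-(phenylsulfanyl)butanoate | COC(=O)[C@H](C)CC(=O)Sc1ccccc1 | intermediate
19 | dicyclohexylboron E(O)-enolate of 18 (boryloxy group trans to the C13 substituent) | COC(=O)[C@H](C)/C=C(/OB(C1CCCCC1)C1CCCCC1)Sc1ccccc1 | intermediate (not isolated)
20 | methyl (2R,3R,4R,5S,6S)-10-chloro-6-(dimethoxymethyl)-5-ethyl-4-hydroxy-2-methyl-3-[(phenylsulfanyl)carbonyl]decanoate | COC(OC)[C@@H](CCCCCl)[C@H](CC)[C@@H](O)[C@@H]([C@@H](C)C(=O)OC)C(=O)Sc1ccccc1 | intermediate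
21 | methyl (2R,3R,4R,5S,6S)-4-{[tert-butyl(dimethyl)silyl]oxy}-10-chloro-6-(dimethoxymethyl)-5-ethyl-2-methyl-3-[(phenylsulfanyl)carbonyl]decanoate | COC(OC)[C@@H](CCCCCl)[C@H](CC)[C@@H](O[Si](C)(C)C(C)(C)C)[C@@H]([C@@H](C)C(=O)OC)C(=O)Sc1ccccc1 | intermediate
22 | tert-butyl (4R)-4-formyl-2,2-dimethyl-1,3-oxazolidine-3-carboxylate (D-serine-derived aldehyde) | O=C[C@H]1COC(C)(C)N1C(=O)OC(C)(C)C | starting material
23 | methyl 2-(bromomethyl)prop-2-enoate | C=C(CBr)C(=O)OC | starting material
24 | [2-(methoxycarbonyl)prop-2-en-1-yl]zinc bromide | C=C(C[Zn]Br)C(=O)OC | intermediate (not isolated)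
25 | methyl 2-{(2S)-2-hydroxy-2-[(4R)-3-(tert-butoxycarbonyl)-2,2-dimethyl-1,3-oxazolidin-4-yl]ethyl}prop-2-enoate | C=C(C[C@H](O)[C@H]1COC(C)(C)N1C(=O)OC(C)(C)C)C(=O)OC | intermediate (not isolated)
26 | tert-butyl (4R)-2,2-dimethyl-4-[(2S)-4-methylidene-5-oxooxolan-2-yl]-1,3-oxazolidine-3-carboxylate | CC(C)(C)OC(=O)N1[C@H](COC1(C)C)[C@@H]1CC(=C)C(=O)O1 | intermediate
27 | tert-butyl (4R)-2,2-dimethyl-4-[(2S,4S)-4-methyl-5-oxooxolan-2-yl]-1,3-oxazolidine-3-carboxylate | CC(C)(C)OC(=O)N1[C@H](COC1(C)C)[C@@H]1C[C@H](C)C(=O)O1 | intermediate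
28 | tert-butyl N-[(1R)-2-hydroxy-1-[(2S,4S)-4-methyl-5-oxooxolan-2-yl]ethyl]carbamate | CC(C)(C)OC(=O)N[C@H](CO)[C@@H]1C[C@H](C)C(=O)O1 | intermediate
29 | tert-butyl N-[(1S)-2-iodo-1-[(2S,4S)-4-methyl-5-oxooxolan-2-yl]ethyl]carbamate | CC(C)(C)OC(=O)N[C@H](CI)[C@@H]1C[C@H](C)C(=O)O1 | intermediate
30 | {(2S)-2-[(tert-butoxycarbonyl)amino]-2-[(2S,4S)-4-methyl-5-oxooxolan-2-yl]ethyl}zinc iodide | CC(C)(C)OC(=O)N[C@H](C[Zn]I)[C@@H]1C[C@H](C)C(=O)O1 | intermediate (not isolated)
31 | methyl (2R,3R,4R,5S,6S)-3-{(3R)-3-[(tert-butoxycarbonyl)amino]-3-[(2S,4S)-4-methyl-5-oxooxolan-2-yl]propanoyl}-4-{[tert-butyl(dimethyl)silyl]oxy}-10-chloro-6-(dimethoxymethyl)-5-ethyl-2-methyldecanoate | COC(OC)[C@@H](CCCCCl)[C@H](CC)[C@@H](O[Si](C)(C)C(C)(C)C)[C@@H]([C@@H](C)C(=O)OC)C(=O)C[C@@H](NC(=O)OC(C)(C)C)[C@@H]1C[C@H](C)C(=O)O1 | intermediate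
32 | methyl (2R,3R,4R,5S,6S)-3-{(3R)-3-[(tert-butoxycarbonyl)amino]-3-[(2S,4S)-4-methyl-5-oxooxolan-2-yl]propanoyl}-4-{[tert-butyl(dimethyl)silyl]oxy}-10-chloro-5-ethyl-6-formyl-2-methyldecanoate (open-chain keto aldehyde) | O=C[C@@H](CCCCCl)[C@H](CC)[C@@H](O[Si](C)(C)C(C)(C)C)[C@@H]([C@@H](C)C(=O)OC)C(=O)C[C@@H](NC(=O)OC(C)(C)C)[C@@H]1C[C@H](C)C(=O)O1 | intermediate
33 | methyl (2R)-2-[(1R,2R,3S,4S,6R)-6-{(2R)-2-[(tert-butoxycarbonyl)amino]-2-[(2S,4S)-4-methyl-5-oxooxolan-2-yl]ethyl}-2-{[tert-butyl(dimethyl)silyl]oxy}-4-(4-chlorobutyl)-3-ethyl-6-hydroxy-5-oxocyclohexyl]propanoate (ring C ketol before lactonization) | CC[C@H]1[C@H](CCCCCl)C(=O)[C@@](O)(C[C@@H](NC(=O)OC(C)(C)C)[C@@H]2C[C@H](C)C(=O)O2)[C@H]([C@@H](C)C(=O)OC)[C@@H]1O[Si](C)(C)C(C)(C)C | intermediate (not isolated)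
34 | tert-butyl N-[(1R)-2-[(3R,3aR,4R,5S,6S,7aR)-4-{[tert-butyl(dimethyl)silyl]oxy}-6-(4-chlorobutyl)-5-ethyl-3-methyl-2,7-dioxooctahydro-1-benzofuran-7a-yl]-1-[(2S,4S)-4-methyl-5-oxooxolan-2-yl]ethyl]carbamate (ring C/D keto lactone) | CC[C@H]1[C@H](CCCCCl)C(=O)[C@]2(C[C@@H](NC(=O)OC(C)(C)C)[C@@H]3C[C@H](C)C(=O)O3)OC(=O)[C@H](C)[C@@H]2[C@@H]1O[Si](C)(C)C(C)(C)C | intermediate
35 | (3R,3aR,4R,5S,6S,7aR)-7a-{(2R)-2-amino-2-[(2S,4S)-4-methyl-5-oxooxolan-2-yl]ethyl}-4-{[tert-butyl(dimethyl)silyl]oxy}-6-(4-chlorobutyl)-5-ethyl-3-methylhexahydro-1-benzofuran-2,7-dione | CC[C@H]1[C@H](CCCCCl)C(=O)[C@]2(C[C@@H](N)[C@@H]3C[C@H](C)C(=O)O3)OC(=O)[C@H](C)[C@@H]2[C@@H]1O[Si](C)(C)C(C)(C)C | intermediate (not isolated)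
36 | tricyclic imine: N4=C9a 1-pyrroline fused to rings C and D, C9 (S) bearing H and the 4-chlorobutyl chain, 11-O-TBS, lactone E on C3 | CC[C@H]1[C@H](CCCCCl)C2=N[C@@H]([C@@H]3C[C@H](C)C(=O)O3)C[C@]24OC(=O)[C@H](C)[C@@H]4[C@@H]1O[Si](C)(C)C(C)(C)C | intermediate
37 | 4-iodobutyl analogue of 36 | CC[C@H]1[C@H](CCCCI)C2=N[C@@H]([C@@H]3C[C@H](C)C(=O)O3)C[C@]24OC(=O)[C@H](C)[C@@H]4[C@@H]1O[Si](C)(C)C(C)(C)C | intermediate (not isolated)
38 | pentacyclic iminium iodide: N4–C5 bond formed, C9a=N4 cationic, C9–H still present, 11-O-TBS | CC[C@H]1[C@H]2C3=[N+](CCCC2)[C@@H]([C@@H]2C[C@H](C)C(=O)O2)C[C@]32OC(=O)[C@H](C)[C@@H]2[C@@H]1O[Si](C)(C)C(C)(C)C.[I-] | intermediate (not isolated)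
39 | 11-O-(tert-butyldimethylsilyl) ether of the target | CC[C@H]1C2=C3N(CCCC2)[C@@H]([C@@H]2C[C@H](C)C(=O)O2)C[C@]32OC(=O)[C@H](C)[C@@H]2[C@@H]1O[Si](C)(C)C(C)(C)C | intermediate
40 | CNP0154902.3 (1R,3R,10S,11R,12R,13R,18S,20S in the numbering used here) | CC[C@H]1C2=C3N(CCCC2)[C@@H]([C@@H]2C[C@H](C)C(=O)O2)C[C@]32OC(=O)[C@H](C)[C@@H]2[C@@H]1O | target

Total step count: 22. Longest linear sequence: 13 steps (2, 3, 4, 5, 6, 11, 12, 17, 18, 19, 20, 21, 22); the thioester branch (7–10) and the lactone E branch (13–16) join it at steps 11 and 17.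

Steps most likely to fail

Step 11. The aldol may give the wrong isomers through erosion of the E(O) enolate geometry of the S-phenyl thioester, weak facial discrimination by the C13 centre, or lactonization of the adduct onto C14 before silylation. The fallback makes the same C11–C12 bond by enamine catalysis, setting out from 18 and 11. Thioester 18 would be reduced with Et3SiH and Pd/C (Fukuyama reduction) to methyl (2R)-2-methyl-4-oxobutanoate F1. Slow addition of F1 to 11 in DMF with D-proline at 4 °C should give, through the hydrogen-bonded enamine aldol transition state (anti, catalyst-controlled and Felkin-matched), the β-hydroxy aldehyde F2. TBSOTf/2,6-lutidine would give the silyl ether aldehyde F3, Pinnick oxidation (NaClO2, NaH2PO4, 2-methylbut-2-ene) the carboxylic acid F4, and PhSH, DCC and DMAP would return to the route at 21.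

Step 17. The coupling may stall through slow acyl–sulfur insertion at the hindered, α-branched thioester, or the alkylzinc may be lost by β-elimination of the carbamate. The fallback forms the ketone without a preformed organometal, setting out from 21 and 29. Thioester 21 would be hydrolysed (AgNO3, 2,6-lutidine, THF/H2O) to the carboxylic acid F4 and converted with 1-chloro-N,N,2-trimethylprop-1-en-1-amine in CH2Cl2 into the acid chloride F5. Nickel-catalysed reductive cross-electrophile coupling of F5 with iodide 29 (NiCl2(dme), 4,4'-di-tert-butyl-2,2'-bipyridine, Mn powder, DMA, rt) would return to the route at 31.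

Step 19. The carbene step may be diverted into base-mediated aldol closure through the C12 or C9 enolate, β-elimination of the C11 silyloxy group, or a ketol addition that does not equilibrate at C1, so that lactonization stalls. The fallback closes ring C reductively, setting out from 32. SmI2 in THF at −78 °C should effect ketyl–carbonyl pinacol cyclization to the cis-1,2-diol, whose tertiary samarium alkoxide closes lactone D to give the C9a hydroxy lactone F6; a C1 epimer unable to lactonize would be separated. Dess–Martin periodinane would oxidize the secondary C9a alcohol and return to the route at 34.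

Further compounds
F1 | step 11 | methyl (2R)-2-methyl-4-oxobutanoate | COC(=O)[C@H](C)CC=O
F2 | step 11 | β-hydroxy aldehyde: methyl (2R,3R,4R,5S,6S)-10-chloro-6-(dimethoxymethyl)-5-ethyl-3-formyl-4-hydroxy-2-methyldecanoate | COC(OC)[C@@H](CCCCCl)[C@H](CC)[C@@H](O)[C@@H]([C@@H](C)C(=O)OC)C=O
F3 | step 11 | silyl ether aldehyde: methyl (2R,3R,4R,5S,6S)-4-{[tert-butyl(dimethyl)silyl]oxy}-10-chloro-6-(dimethoxymethyl)-5-ethyl-3-formyl-2-methyldecanoate | COC(OC)[C@@H](CCCCCl)[C@H](CC)[C@@H](O[Si](C)(C)C(C)(C)C)[C@@H]([C@@H](C)C(=O)OC)C=O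
F4 | step 11 | carboxylic acid: (2R,3R,4S,5S)-3-{[tert-butyl(dimethyl)silyl]oxy}-9-chloro-5-(dimethoxymethyl)-4-ethyl-2-[(2R)-1-methoxy-1-oxopropan-2-yl]nonanoic acid | COC(OC)[C@@H](CCCCCl)[C@H](CC)[C@@H](O[Si](C)(C)C(C)(C)C)[C@@H]([C@@H](C)C(=O)OC)C(=O)O
F5 | step 17 | acid chloride of F4 | COC(OC)[C@@H](CCCCCl)[C@H](CC)[C@@H](O[Si](C)(C)C(C)(C)C)[C@@H]([C@@H](C)C(=O)OC)C(Cl)=O
F6 | step 19 | C9a hydroxy lactone: 34 with CH–OH in place of the C9a ketone, hydroxyl cis to the C1 oxygen | CC[C@H]1[C@H](CCCCCl)[C@H](O)[C@]2(C[C@@H](NC(=O)OC(C)(C)C)[C@@H]3C[C@H](C)C(=O)O3)OC(=O)[C@H](C)[C@@H]2[C@@H]1O[Si](C)(C)C(C)(C)C
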